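Locants C1–C8 of the bicyclo[3.2.1]octane core are used throughout, also for the ring atoms of the aromatic precursors: C1 prenyl bridgehead, C2 ketone, C3 isobutyryl carbon, C4 enol carbon, C5 methyl bridgehead, C6 carbinol-bearing CH, C7 CH2, C8 bridging ketone. O2, O4 and O8 are the oxygens on C2, C4 and C8.

## The problem

Target 16 is a bicyclo[3.2.1]oct-3-ene-2,8-dione: an enolised acyl-β-diketone ring (C1–C2–C3–C4–C5–C8) bridged across its two quaternary carbons C1 and C5 by the two-carbon unit C7–C6. The bridge can only be cis, so C1 and C5 are not independent of each other. Two stereochemical questions remain: the endo orientation of the Me2C(OH) group at C6 (on the side of the C2–C3–C4 bridge), and the absolute sense. Either C6 is set first and dictates both bridgeheads, or the bridge-forming event that fixes C1 and C5 is made to fix C6 as well. The enol is acidic and chelating, and because C1 and C5 are quaternary the 1,3-dicarbonyl units are open to retro-Claisen cleavage by nucleophilic base; the prenyl alkene is sensitive to acid and electrophilic oxidants; the tertiary alcohol can dehydrate or close a hemiketal on C4. The six-membered ring carries oxygen on C2, C4 and C8 and carbon on C1, C3 and C5, which is the pattern of a C-methyl, C-alkyl acylphloroglucinol that has lost aromaticity by forming two bonds at C1 and C5. What has been added across C1 and C5 is the vinyl group of 2-methylbut-3-en-2-ol (9), and its carbinol oxygen, lying endo, can be joined to O4 through a single silicon atom. A synthesis therefore has to unite an oxidised phloroglucinol ring with an unactivated vinyl group in a defined orientation, and to tell apart three phenolic oxygens that differ only in their neighbours.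

## Retrosynthesis

**16 from 15.** The two Si–O bonds of a diisopropylsilylene spanning O4 and the carbinol oxygen are cut. One silicon masks the acidic enol and the tertiary alcohol together, so the free triketone appears only in the last step. The forward reaction is a fluoride cleavage that must spare the prenyl group and the bridgehead ketones.

**15 from 13 and 14.** The trisubstituted double bond of the prenyl group is cut back to an allyl group plus 2-methylbut-2-ene (14). Carrying prenyl through the oxidation was the neighbouring option. It is set aside because the trisubstituted alkene is the most electron-rich site after the phenol and because allyl can be delivered to C1 without any C-alkylation chemistry (see 12). The forward reaction is a cross-metathesis on the only alkene of 13.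

**13 from 12.** Both ring bonds of the five-membered ring, C1–C7 and C5–C6, are cut at once. This removes all three stereocentres and leaves a flat hexasubstituted arene whose O4 carries the vinyl carbinol on a silicon tether. The neighbouring cuts are weaker: alkylation at C1 followed by enolate closure at C5 gives no handle on the C6 orientation, and closing the six-membered ring last has to bridge a cyclopentanone. The forward reaction asks four things: oxidation of the one free phenol (O8–H) to a cation; addition of the tethered alkene across C1 and C5 and not across C1 and C3; endo delivery, which the seven-membered siloxane ring enforces; and face selection by a chiral trivalent-iodine oxidant. O2 is kept as a silyl ether so that O8 is the only hydroxyl the oxidant can bind.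

**12 from 11.** The C1–CH2 bond of the allyl group is cut and the allyl placed on O8. A [3,3] shift can only reach C1, because the other ortho carbon (C5) bears the methyl group, and it frees O8–H in the same event. Direct C-allylation would have to precede the differentiation of the oxygens and would make O2 and O4 indistinguishable. The forward reaction is a thermal isomerisation that the two silyl ethers must survive.

**11 from 7, 8 and 9.** The two Si–O bonds of the tether are cut to the phenol 7, the silyl bis(triflate) 8 and the tertiary allylic alcohol 9. The hindered, chelated O4–H is the only hydroxyl left in 7, so no selectivity is asked, only reactivity. This is the reason for choosing a bis(triflate).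

**7 from 5 and 6; 5 from 3 and 4.** The O2–Si and O8–C bonds are cut. The three hydroxyls of 3 are addressed in their natural order of reactivity: the non-chelated para hydroxyl O8 is alkylated first with allyl bromide (4), and the less hindered of the two chelated hydroxyls (O2, next to a ring C–H) is then silylated with 6. O4, buttressed between methyl and acyl, remains. This works only while C1 is unsubstituted, which is why the C1 substituent arrives later from O8.

**3 from 1 and 2.** The C3–acyl bond is cut. The two free ring positions of 2-methylbenzene-1,3,5-triol (1) are equivalent, so acylation with 2 is unambiguous and gives a fully defined pentasubstituted ring in one step.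

## Roads not taken

**Alternative 1: Wagner–Meerwein contraction of a bicyclo[3.3.1]nonane carbinol.** The C6–C7 bond is made by a 1,2-shift. The equatorial C6 hydroxyl of the ring-expanded carbinol A1 is ionised as its triflate, the antiperiplanar C7 migrates from the CMe2 carbon to C6, and the exocyclic tertiary cation is trapped by water to give A2.
- Merits: the shift is stereospecific, so one stereocentre of A1 sets C6 and delivers the carbinol. Bicyclo[3.3.1]nonane triones are the best-studied cores of this family, so A1 could draw on established, also enantioselective, annulations. In the founding of its absolute stereochemistry this road is better than the chosen plan.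
- Weak points: A1 is larger and more congested than 16 and needs its own multistep synthesis with the hydroxyl correctly equatorial. The tertiary cation is born endo, next to the C4 enol ether oxygen, so loss of a proton or capture by that oxygen can compete with water. A2 still lacks the isobutyryl group and carries a methyl ether, so two further steps are needed.
- Comparison: the chosen plan sets against it that the complete skeleton, acyl group included, arises in one step from a flat arene without a skeletal detour.

**Alternative 2: carbinol-tethered malonyl annulation of a cyclopentanone.** The C4–C5 and C1–C2 bonds are cut. The malonate half-ester A3 is activated, C-acylates C5, and on heating releases an acylketene that acylates C1 to give the des-isobutyryl bicycle A4.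
- Merits: C6 is set in a simple cyclopentanone by conventional asymmetric chemistry, and the tether forces the first acylation cis to the carbinol. Relative and absolute configuration are thus better secured than in the chosen plan.
- Weak points: bridging the two α-carbons of a cyclopentanone with three atoms gives the more strained [3.2.1] system. Both acylations create quaternary centres and O-acylation competes. The thermal release of an acylketene from a β-keto lactone at a quaternary carbon is not a standard fragmentation, and the freed tertiary alcohol can recapture the ketene. A4 still needs C3 acylation.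
- Comparison: the chosen plan sets against this its convergence, with all carbons and the acyl group in place before the ring-forming event, and a ring closure that relieves no more strain than a cycloaddition can pay for.

**Alternative 3: desymmetrising Dieckmann condensation.** The C5–C8 bond is cut. The lactone enolate of A5 attacks one of two diastereotopic malonate esters to give the cis-fused β-keto ester A6.
- Merits: the reaction type is robust, the cis ring fusion is obligatory, and the lactone stereocentre (C6) controls C5 directly. For early, conventional stereocontrol it is as good as Alternative 2.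
- Weak points: the choice between the two esters, which sets C1, rests on remote induction. A6 is a non-enolisable β-keto ester and is exposed to retro-Dieckmann cleavage. The real difficulty is postponed: the six-membered ring must still be closed by inserting C3 between a neopentyl ester and a hindered lactone carbonyl, and then acylated.
- Comparison: the chosen plan is far shorter after its key step. Its price is that its stereocontrol is reagent-based and untested.

Key step: step 6

**Assumptions.**
- 2-Methylbenzene-1,3,5-triol (1) and the silyl bis(triflate) 8 are taken as commercial. The chiral aryl-λ3-iodane diacetate of step 6 is made from the known C2-symmetric iodoarene by peracetic acid oxidation.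
- Which antipode of the iodane leads to the (1R,5R,6S) series cannot be predicted with confidence. The (R,R) reagent is written, and its mirror image would be used if the sense proved opposite.

## Route

Step 1
Reactants: 1 2-methylbenzene-1,3,5-triol; 2 2-methylpropanoyl chloride (isobutyryl chloride)
Product: 3 1-(2,4,6-trihydroxy-3-methylphenyl)-2-methylpropan-1-one
Conditions: AlCl3 (3.5 equiv), PhNO2–CH2Cl2, 0 → 40 °C; aq. HCl
Reagents that add atoms: 2-methylpropanoyl chloride (2), CC(C)C(Cl)=O
Why: Friedel–Crafts acylation of a phloroglucinol; the two unsubstituted ring carbons of 1 are equivalent, so a single C-acyl product can form, and the aryl ketone is deactivated towards a second acylation.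

Step 2
Reactants: 3 1-(2,4,6-trihydroxy-3-methylphenyl)-2-methylpropan-1-one; 4 3-bromoprop-1-ene (allyl bromide)
Product: 5 1-[2,6-dihydroxy-3-methyl-4-(prop-2-en-1-yloxy)phenyl]-2-methylpropan-1-one (O8-allyl ether)
Conditions: K2CO3 (1.1 equiv), allyl bromide (1.05 equiv), acetone, rt
Reagents that add atoms: allyl bromide (4), C=CCBr
Why: Williamson ether synthesis; the hydroxyl para to the acyl group is the most acidic and the only one not held in a hydrogen bond to the carbonyl, so one equivalent of base and halide should alkylate it in preference to the two chelated hydroxyls.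

Step 3
Reactants: 5 1-[2,6-dihydroxy-3-methyl-4-(prop-2-en-1-yloxy)phenyl]-2-methylpropan-1-one; 6 tert-butyl(chloro)dimethylsilane
Product: 7 1-[2-{[tert-butyl(dimethyl)silyl]oxy}-6-hydroxy-5-methyl-4-(prop-2-en-1-yloxy)phenyl]-2-methylpropan-1-one (O2 silylated, O4–H free)
Conditions: TBSCl (1.05 equiv), imidazole, CH2Cl2, 0 °C
Reagents that add atoms: tert-butyl(chloro)dimethylsilane (6), CC(C)(C)[Si](C)(C)Cl
Why: O-silylation of a phenol with a bulky chlorosilane; of the two chelated hydroxyls the one beside the ring C–H is less hindered than the one buttressed between C-methyl and acyl, and after one silylation the remaining hydroxyl holds the only hydrogen bond to the carbonyl and resists a second.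

Step 4
Reactants: 7 1-[2-{[tert-butyl(dimethyl)silyl]oxy}-6-hydroxy-5-methyl-4-(prop-2-en-1-yloxy)phenyl]-2-methylpropan-1-one; 8 di(propan-2-yl)silanediyl bis(trifluoromethanesulfonate); 9 2-methylbut-3-en-2-ol
Product: 11 1-[2-{[tert-butyl(dimethyl)silyl]oxy}-5-methyl-6-({[(2-methylbut-3-en-2-yl)oxy]di(propan-2-yl)silyl}oxy)-4-(prop-2-en-1-yloxy)phenyl]-2-methylpropan-1-one, via aryloxysilyl triflate 10 (not isolated)
Conditions: 8 (1.1 equiv), 2,6-lutidine, CH2Cl2, −78 → 0 °C; then 9 (3 equiv), 0 °C → rt
Reagents that add atoms: di(propan-2-yl)silanediyl bis(trifluoromethanesulfonate) (8), CC(C)[Si](OS(=O)(=O)C(F)(F)F)(OS(=O)(=O)C(F)(F)F)C(C)C; 2-methylbut-3-en-2-ol (9), CC(C)(O)C=C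
Why: stepwise formation of an unsymmetrical silaketal from a dialkylsilyl bis(triflate); the first triflate is reactive enough for the hindered, chelated phenol, and the aryloxysilyl triflate is then taken up by the tertiary alcohol used in excess, with 2,6-lutidine buffering the acid so that the TBS and allyl ethers are untouched.

Step 5
Reactants: 11 1-[2-{[tert-butyl(dimethyl)silyl]oxy}-5-methyl-6-({[(2-methylbut-3-en-2-yl)oxy]di(propan-2-yl)silyl}oxy)-4-(prop-2-en-1-yloxy)phenyl]-2-methylpropan-1-one
Product: 12 1-[2-{[tert-butyl(dimethyl)silyl]oxy}-4-hydroxy-5-methyl-6-({[(2-methylbut-3-en-2-yl)oxy]di(propan-2-yl)silyl}oxy)-3-(prop-2-en-1-yl)phenyl]-2-methylpropan-1-one (C1 allyl, O8–H free, O2 TBS, O4 tether)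
Conditions: 1,2-dichlorobenzene, 180 °C, sealed tube
Reagents that add atoms: none
Why: aromatic Claisen rearrangement; C1 is the only unsubstituted ortho carbon of the O8-allyl ether, so the [3,3] shift delivers allyl there and tautomerisation frees O8–H, and no O-allyl group remains that could rearrange further.

Step 6
Reactants: 12 1-[2-{[tert-butyl(dimethyl)silyl]oxy}-4-hydroxy-5-methyl-6-({[(2-methylbut-3-en-2-yl)oxy]di(propan-2-yl)silyl}oxy)-3-(prop-2-en-1-yl)phenyl]-2-methylpropan-1-one
Product: 13 cyclic di(propan-2-yl)silylene, bridging the C4 enol oxygen and the carbinol oxygen, of (1R,5R,6S)-4-hydroxy-6-(2-hydroxypropan-2-yl)-5-methyl-3-(2-methylpropanoyl)-1-(prop-2-en-1-yl)bicyclo[3.2.1]oct-3-ene-2,8-dione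
Conditions: (R,R)-ArI(OAc)2 (1.1 equiv; Ar = 2,6-bis{[(2R)-1-(mesitylamino)-1-oxopropan-2-yl]oxy}phenyl), CH2Cl2, (CF3)2CHOH as additive, −40 → −20 °C
Reagents that add atoms: none
Why: Proposed new method: ligand exchange of the only free hydroxyl, O8–H, on the trivalent-iodine centre and loss of the iodoarene turn the ring into a 2,4-bis(silyloxy)pentadienyl cation C1–C2–C3–C4–C5 whose termini flank the nascent C8 carbonyl, and the tethered vinyl group adds across these termini (C7 to C1, C6 to C5) in a cationic (5+2) cycloaddition that is probably concerted but asynchronous with the terminal carbon C7 bonding first; the bis(silyloxy)allyl cation left over C2–C3–C4 is then discharged when acetate takes the unhindered tert-butyldimethylsilyl group from O2. The closest known reaction type is the oxidative-dearomatisation-induced cationic (5+2) cycloaddition of p-alkoxyphenols with alkenes, which gives bicyclo[3.2.1]octenediones, but it has not been shown for an acylphloroglucinol or through a silicon tether. The five-membered ring C1–C7–C6–C5–C8 closes in the cycloaddition mode across the two ends of the oxyallyl unit C1–C8–C5, and the seven-membered siloxane ring C4–O–Si–O–CMe2–C6–C5 closes with it, which is what turns the addition of a poor π-nucleophile into an intramolecular event. C1 and C5 become cis bridgeheads by necessity, and C6 is set by the tether, which can span O4 and the carbinol oxygen only if the Me2C–O group ends endo, over the C2–C3–C4 bridge. The absolute sense is to come from the C2-symmetric chiral iodane, which is expected to be still bound to O8 when the first bond forms at the adjacent carbon, as in enantioselective ortho-dearomatisations of phenols with such reagents. The step needs the internal alkene carbon to choose C5 over C3, which the isobutyryl group secures by making C3 the hindered centre whose bonding would break the acyl conjugation and by leaving only O8 free to become the bridging carbonyl; it also needs the oxidant to choose the phenol over the alkenes, for which the spectator is allyl and not prenyl.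

Step 7
Reactants: 13 cyclic di(propan-2-yl)silylene of the 1-allyl bicycle; 14 2-methylbut-2-ene
Product: 15 cyclic di(propan-2-yl)silylene, bridging the C4 enol oxygen and the carbinol oxygen, of (1R,5R,6S)-4-hydroxy-6-(2-hydroxypropan-2-yl)-5-methyl-1-(3-methylbut-2-en-1-yl)-3-(2-methylpropanoyl)bicyclo[3.2.1]oct-3-ene-2,8-dione
Conditions: second-generation Grubbs catalyst (H2IMes)(PCy3)Cl2Ru=CHPh (5 mol %), 2-methylbut-2-ene (excess), CH2Cl2, 40 °C
Reagents that add atoms: 2-methylbut-2-ene (14), CC=C(C)C
Why: olefin cross-metathesis of a terminal allyl group with 2-methylbut-2-ene, the standard conversion of allyl into prenyl at a quaternary carbon; 13 contains no other alkene and the enol is capped, so the catalyst meets no competing or chelating site.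

Step 8
Reactants: 15 cyclic di(propan-2-yl)silylene of the 1-prenyl bicycle
Product: 16 (1R,5R,6S)-4-hydroxy-6-(2-hydroxypropan-2-yl)-5-methyl-1-(3-methylbut-2-en-1-yl)-3-(2-methylpropanoyl)bicyclo[3.2.1]oct-3-ene-2,8-dione
Conditions: HF·pyridine, THF, 0 °C → rt
Reagents that add atoms: none
Why: fluoride-driven cleavage of both Si–O bonds of the silylene, which releases the C4 enol and the tertiary alcohol under mildly acidic, non-nucleophilic conditions that touch neither the prenyl group nor the stereocentres.

## Compound list

1 | 2-methylbenzene-1,3,5-triol | Cc1c(O)cc(O)cc1O | starting material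
2 | 2-methylpropanoyl chloride | CC(C)C(Cl)=O | starting material
3 | 1-(2,4,6-trihydroxy-3-methylphenyl)-2-methylpropan-1-one | CC(C)C(=O)c1c(O)cc(O)c(C)c1O | intermediate
4 | 3-bromoprop-1-ene (allyl bromide) | C=CCBr | starting material
5 | 1-[2,6-dihydroxy-3-methyl-4-(prop-2-en-1-yloxy)phenyl]-2-methylpropan-1-one | CC(C)C(=O)c1c(O)cc(OCC=C)c(C)c1O | intermediate
6 | tert-butyl(chloro)dimethylsilane | CC(C)(C)[Si](C)(C)Cl | starting material
7 | 1-[2-{[tert-butyl(dimethyl)silyl]oxy}-6-hydroxy-5-methyl-4-(prop-2-en-1-yloxy)phenyl]-2-methylpropan-1-one | CC(C)C(=O)c1c(O[Si](C)(C)C(C)(C)C)cc(OCC=C)c(C)c1O | intermediate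
8 | di(propan-2-yl)silanediyl bis(trifluoromethanesulfonate) | CC(C)[Si](OS(=O)(=O)C(F)(F)F)(OS(=O)(=O)C(F)(F)F)C(C)C | starting material
9 | 2-methylbut-3-en-2-ol | CC(C)(O)C=C | starting material
10 | aryloxy[di(propan-2-yl)]silyl trifluoromethanesulfonate of 7 (Si on the hydroxyl between methyl and acyl) | CC(C)C(=O)c1c(O[Si](C)(C)C(C)(C)C)cc(OCC=C)c(C)c1O[Si](C(C)C)(C(C)C)OS(=O)(=O)C(F)(F)F | intermediate (not isolated)
11 | 1-[2-{[tert-butyl(dimethyl)silyl]oxy}-5-methyl-6-({[(2-methylbut-3-en-2-yl)oxy]di(propan-2-yl)silyl}oxy)-4-(prop-2-en-1-yloxy)phenyl]-2-methylpropan-1-one | CC(C)C(=O)c1c(O[Si](C)(C)C(C)(C)C)cc(OCC=C)c(C)c1O[Si](C(C)C)(C(C)C)OC(C)(C)C=C | intermediate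
12 | 1-[2-{[tert-butyl(dimethyl)silyl]oxy}-4-hydroxy-5-methyl-6-({[(2-methylbut-3-en-2-yl)oxy]di(propan-2-yl)silyl}oxy)-3-(prop-2-en-1-yl)phenyl]-2-methylpropan-1-one | CC(C)C(=O)c1c(O[Si](C)(C)C(C)(C)C)c(CC=C)c(O)c(C)c1O[Si](C(C)C)(C(C)C)OC(C)(C)C=C | intermediate
13 | cyclic di(propan-2-yl)silylene (C4 enol O / carbinol O) of (1R,5R,6S)-4-hydroxy-6-(2-hydroxypropan-2-yl)-5-methyl-3-(2-methylpropanoyl)-1-(prop-2-en-1-yl)bicyclo[3.2.1]oct-3-ene-2,8-dione | C=CC[C@@]12C[C@H](C(C)(C)O[Si]3(C(C)C)C(C)C)[C@@](C)(C1=O)C(O3)=C(C(=O)C(C)C)C2=O | intermediate
14 | 2-methylbut-2-ene | CC=C(C)C | starting material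
15 | cyclic di(propan-2-yl)silylene (C4 enol O / carbinol O) of (1R,5R,6S)-4-hydroxy-6-(2-hydroxypropan-2-yl)-5-methyl-1-(3-methylbut-2-en-1-yl)-3-(2-methylpropanoyl)bicyclo[3.2.1]oct-3-ene-2,8-dione | CC(C)=CC[C@@]12C[C@H](C(C)(C)O[Si]3(C(C)C)C(C)C)[C@@](C)(C1=O)C(O3)=C(C(=O)C(C)C)C2=O | intermediate
16 | (1R,5R,6S)-4-hydroxy-6-(2-hydroxypropan-2-yl)-5-methyl-1-(3-methylbut-2-en-1-yl)-3-(2-methylpropanoyl)bicyclo[3.2.1]oct-3-ene-2,8-dione | CC(C)=CC[C@@]12C[C@H](C(C)(C)O)[C@@](C)(C1=O)C(O)=C(C(=O)C(C)C)C2=O | target

## Step count and least certain steps

Total: 8 steps. Longest linear sequence: 8 steps (1 to 16).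

**Step 6 (key step, proposed new method).** Three processes may defeat it.
- Capture of the cation by acetate or the fluoro alcohol, or loss of a proton from the C5 methyl or the C1 methylene, may outrun the addition of a vinyl group that is inductively deactivated by its allylic oxygen.
- The internal alkene carbon may bond at C3 instead of C5.
- Face selection may be lost if the cation leaves the chiral iodane before the alkene arrives.

The fallback uses known reaction types, abandons the tether and sets out from 3. C-Prenylation with prenyl bromide in aqueous KOH should give 1-[2,4,6-trihydroxy-3-methyl-5-(3-methylbut-2-en-1-yl)phenyl]-2-methylpropan-1-one F1. Separately, Sharpless epoxidation of 3-methylbut-2-en-1-ol (Ti(OiPr)4, L-(+)-diethyl tartrate, t-BuOOH) should give [(2S)-3,3-dimethyloxiran-2-yl]methanol F2, and tosylation its 4-methylbenzenesulfonate F3. Alkylative dearomatisation of F1 with F3 (LiN(SiMe3)2, THF, 0 °C → rt) should place the epoxymethyl group on C1 to give the dearomatised epoxy dienone F4. Its C5 enolate should then open the epoxide at the secondary carbon with inversion in a 5-exo closure, which comes back to the route at 16 with C6 already (S). Its limits are these: alkylation may also occur at the methyl-bearing carbon or on oxygen, and the two faces of C1 are not distinguished, so at most half of the material can close to the endo series and the rest has to be removed by chromatography.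

**Step 3.** Silylation may fail to discriminate the two chelated hydroxyls, since they differ only by a neighbouring C–H versus C–CH3. The fallback moves the discrimination to O-alkylation, which for C-methyl acylphloroglucinols classically spares the hydroxyl between methyl and acyl, and removes the masks before the oxidation. It sets out from 3.
- Allyl bromide (2.2 equiv) and K2CO3 in acetone should give 1-[2-hydroxy-3-methyl-4,6-bis(prop-2-en-1-yloxy)phenyl]-2-methylpropan-1-one F5.
- Tethering as in step 4 should give its O4 silaketal F6.
- Heating should move one allyl group to C1, giving the O2-allyl ether with free O8–H F7 and the O8-allyl ether with free O2–H F8.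
- Without separation, Pd(PPh3)4 and morpholine should remove the remaining O-allyl group from both, giving the 2,4-dihydroxy precursor F9.
- F9 is oxidised as in step 6 and comes back to the route at 13.

It is second choice because the second allyl ether can undergo a further, dearomatising sigmatropic shift during the heating.

**Step 4.** The doubly flanked, chelated phenol may react sluggishly, a second phenol may displace the remaining triflate to give a symmetrical bis(aryloxy)silane, or the TBS group may be transferred under the acidic salt. The fallback reverses the order of the two Si–O bond formations and makes the phenol the nucleophile. Alcohol 9 is converted with n-BuLi and excess dichlorodi(propan-2-yl)silane into chloro[(2-methylbut-3-en-2-yl)oxy]di(propan-2-yl)silane F10, which is distilled. The sodium phenoxide of 7 (NaH, THF) is then silylated with F10, which comes back to the route at 11.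

**Step 5.** At 180 °C the aryl silyl groups may migrate between phenolic oxygens once O8–H has formed, or the silaketal may be lost. The fallback replaces the sigmatropic shift by cross-coupling and sets out from 11. Zerovalent palladium, as Pd(PPh3)4, with morpholine should remove the allyl ether to give the O8 phenol with C1–H F11. N-Bromosuccinimide at 0 °C should brominate the only free ring position to give the C1 bromide F12. Stille coupling with allyltributylstannane and Pd(PPh3)4 then comes back to the route at 12.

**Step 7.** The silylene enol ether, a vinylogous silyl ester, may hydrolyse during the metathesis or on purification, and the freed triketone may bind the ruthenium catalyst. The fallback inverts the order of the last two steps. Cycloadduct 13 is desilylated first (HF·pyridine) to (1R,5R,6S)-4-hydroxy-6-(2-hydroxypropan-2-yl)-5-methyl-3-(2-methylpropanoyl)-1-(prop-2-en-1-yl)bicyclo[3.2.1]oct-3-ene-2,8-dione F13. This stable free enol is then cross-metathesised with 14 under the conditions of step 7, which comes back to the route at 16.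

## Further compounds

F1 | step 6 | 1-[2,4,6-trihydroxy-3-methyl-5-(3-methylbut-2-en-1-yl)phenyl]-2-methylpropan-1-one | CC(C)=CCc1c(O)c(C)c(O)c(C(=O)C(C)C)c1O
F2 | step 6 | [(2S)-3,3-dimethyloxiran-2-yl]methanol | OC[C@@H]1OC1(C)C
F3 | step 6 | [(2S)-3,3-dimethyloxiran-2-yl]methyl 4-methylbenzenesulfonate | Cc1ccc(cc1)S(=O)(=O)OC[C@@H]1OC1(C)C
F4 | step 6 | 6-{[(2S)-3,3-dimethyloxiran-2-yl]methyl}-3,5-dihydroxy-2-methyl-6-(3-methylbut-2-en-1-yl)-4-(2-methylpropanoyl)cyclohexa-2,4-dien-1-one (both epimers at the quaternary ring carbon) | CC(C)=CCC1(C[C@@H]2OC2(C)C)C(=O)C(C)=C(O)C(C(=O)C(C)C)=C1O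
F5 | step 3 | 1-[2-hydroxy-3-methyl-4,6-bis(prop-2-en-1-yloxy)phenyl]-2-methylpropan-1-one | CC(C)C(=O)c1c(OCC=C)cc(OCC=C)c(C)c1O
F6 | step 3 | 1-[3-methyl-2-({[(2-methylbut-3-en-2-yl)oxy]di(propan-2-yl)silyl}oxy)-4,6-bis(prop-2-en-1-yloxy)phenyl]-2-methylpropan-1-one | CC(C)C(=O)c1c(OCC=C)cc(OCC=C)c(C)c1O[Si](C(C)C)(C(C)C)OC(C)(C)C=C
F7 | step 3 | 1-[4-hydroxy-5-methyl-6-({[(2-methylbut-3-en-2-yl)oxy]di(propan-2-yl)silyl}oxy)-3-(prop-2-en-1-yl)-2-(prop-2-en-1-yloxy)phenyl]-2-methylpropan-1-one | CC(C)C(=O)c1c(OCC=C)c(CC=C)c(O)c(C)c1O[Si](C(C)C)(C(C)C)OC(C)(C)C=C
F8 | step 3 | 1-[2-hydroxy-5-methyl-6-({[(2-methylbut-3-en-2-yl)oxy]di(propan-2-yl)silyl}oxy)-3-(prop-2-en-1-yl)-4-(prop-2-en-1-yloxy)phenyl]-2-methylpropan-1-one | CC(C)C(=O)c1c(O)c(CC=C)c(OCC=C)c(C)c1O[Si](C(C)C)(C(C)C)OC(C)(C)C=C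
F9 | step 3 | 1-[2,4-dihydroxy-5-methyl-6-({[(2-methylbut-3-en-2-yl)oxy]di(propan-2-yl)silyl}oxy)-3-(prop-2-en-1-yl)phenyl]-2-methylpropan-1-one | CC(C)C(=O)c1c(O)c(CC=C)c(O)c(C)c1O[Si](C(C)C)(C(C)C)OC(C)(C)C=C
F10 | step 4 | chloro[(2-methylbut-3-en-2-yl)oxy]di(propan-2-yl)silane | CC(C)[Si](Cl)(OC(C)(C)C=C)C(C)C
F11 | step 5 | 1-[2-{[tert-butyl(dimethyl)silyl]oxy}-4-hydroxy-5-methyl-6-({[(2-methylbut-3-en-2-yl)oxy]di(propan-2-yl)silyl}oxy)phenyl]-2-methylpropan-1-one | CC(C)C(=O)c1c(O[Si](C)(C)C(C)(C)C)cc(O)c(C)c1O[Si](C(C)C)(C(C)C)OC(C)(C)C=C
F12 | step 5 | 1-[3-bromo-2-{[tert-butyl(dimethyl)silyl]oxy}-4-hydroxy-5-methyl-6-({[(2-methylbut-3-en-2-yl)oxy]di(propan-2-yl)silyl}oxy)phenyl]-2-methylpropan-1-one | CC(C)C(=O)c1c(O[Si](C)(C)C(C)(C)C)c(Br)c(O)c(C)c1O[Si](C(C)C)(C(C)C)OC(C)(C)C=C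
F13 | step 7 | (1R,5R,6S)-4-hydroxy-6-(2-hydroxypropan-2-yl)-5-methyl-3-(2-methylpropanoyl)-1-(prop-2-en-1-yl)bicyclo[3.2.1]oct-3-ene-2,8-dione | C=CC[C@@]12C[C@H](C(C)(C)O)[C@@](C)(C1=O)C(O)=C(C(=O)C(C)C)C2=O
A1 | alternative 1 | 6-hydroxy-4-methoxy-5,7,7-trimethyl-1-(3-methylbut-2-en-1-yl)bicyclo[3.3.1]non-3-ene-2,9-dione (equatorial 6-hydroxyl) | CC(C)=CC[C@@]12CC(C)(C)[C@H](O)[C@@](C)(C1=O)C(OC)=CC2=O
A2 | alternative 1 | 6-(2-hydroxypropan-2-yl)-4-methoxy-5-methyl-1-(3-methylbut-2-en-1-yl)bicyclo[3.2.1]oct-3-ene-2,8-dione, configured as 16 | CC(C)=CC[C@@]12C[C@H](C(C)(C)O)[C@@](C)(C1=O)C(OC)=CC2=O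
A3 | alternative 2 | malonic acid mono-ester of the tertiary alcohol of 3-(2-hydroxypropan-2-yl)-2-methyl-5-(3-methylbut-2-en-1-yl)cyclopentan-1-one, carbinol-bearing carbon as in 16 | CC(C)=CCC1C[C@H](C(C)(C)OC(=O)CC(O)=O)C(C)C1=O
A4 | alternative 2 | 4-hydroxy-6-(2-hydroxypropan-2-yl)-5-methyl-1-(3-methylbut-2-en-1-yl)bicyclo[3.2.1]oct-3-ene-2,8-dione, configured as 16 | CC(C)=CC[C@@]12C[C@H](C(C)(C)O)[C@@](C)(C1=O)C(O)=CC2=O
A5 | alternative 3 | dimethyl 2-(3-methylbut-2-en-1-yl)-2-[(2,2,4-trimethyl-5-oxooxolan-3-yl)methyl]propanedioate | CC(C)=CCC(C[C@@H]1C(C)(C)OC(=O)C1C)(C(=O)OC)C(=O)OC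
A6 | alternative 3 | methyl 3,3,6a-trimethyl-5-(3-methylbut-2-en-1-yl)-1,6-dioxohexahydro-1H-cyclopenta[c]furan-5-carboxylate, cis ring fusion | CC(C)=CC[C@@]1(C(=O)OC)C[C@@H]2C(C)(C)OC(=O)[C@]2(C)C1=O
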